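**Retrosynthetic overview**
- The strategy rests on the array HO-C6–C7–C11(=C13H2) inside the ten-membered carbocycle C1–C10, with C6 allylic to C4=C5. This is the retron of a [2,3]-Wittig shift of an ether oxygen bridging C6 and C13, so the cyclodecadiene is traced back to a 13-membered bis-allylic ether.
- That ether is opened at the C6–O bond (Williamson) to an acyclic chain whose three trisubstituted olefins all have enoate-type geometry. C4=C5 and C10=C1 come from two Horner–Wadsworth–Emmons reactions, and C7=C11 comes from a Morita–Baylis–Hillman adduct by SN2' bromination.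
- C8 comes from (S)-PMB glycidyl ether. C6 and C7 are set together in the ring contraction. The C14 acetate and the C8 acyloxy side chain are added last.
- Ring order: a temporary O8–C14 butyrolactone is made and then reductively opened. Next comes the 13-membered ether, then its contraction to the ten-membered ring, and finally the 6,12-γ-lactone by oxidation.

Key step: step 20

Remark: germacrane numbering (C1–C15) is used for all intermediates, "ring-cis" means that the two ring carbons on a double bond are cis, and compounds 1 and 7 are taken as catalogue items.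

Step 1
Reactants: 1 (S)-4-methoxybenzyl glycidyl ether; 2 triethyl phosphonoacetate
Product: 4 (5S)-3-(diethoxyphosphoryl)-5-[(4-methoxybenzyloxy)methyl]oxolan-2-one (both C10 epimers), via open-chain hydroxy phosphonoester 3 (not isolated)
Conditions: NaH, 2 in slight excess, DME, 0 → 65 °C; then cold 1 M HCl
Reagents that add atoms: none
Why: The phosphonoacetate anion opens the epoxide at its CH2 terminus (SN2, C8–O bond untouched, so C8 stays S) and the freed C8 alkoxide lactonises onto the ethyl ester (5-exo-trig), the moderate temperature keeping the competing Wadsworth–Emmons cyclopropanation out of reach.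

Step 2
Reactants: 2 triethyl phosphonoacetate; 5 2-(2-bromoethyl)-1,3-dioxolane
Product: 6 ethyl 2-(diethoxyphosphoryl)-4-(1,3-dioxolan-2-yl)butanoate (racemic)
Conditions: NaH, cat. NaI, DMF, 0 → 60 °C
Reagents that add atoms: none
Why: SN2 C-alkylation of the stabilised phosphonate carbanion with a primary bromide joins C3 to C4, and a slight excess of 2 should hold back dialkylation.

Step 3
Reactants: 6 alkylated phosphonoacetate; 7 (4-methoxybenzyloxy)acetaldehyde
Product: 8 ethyl (E)-2-[2-(1,3-dioxolan-2-yl)ethyl]-4-(4-methoxybenzyloxy)but-2-enoate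
Conditions: NaH, THF, 0 °C → rt; chromatographic removal of the Z isomer
Reagents that add atoms: none
Why: Horner–Wadsworth–Emmons olefination of an unhindered aldehyde under equilibrating conditions should favour the E-enoate, in which the ester (C15) is trans to C6 and C3 is therefore cis to C6, the ring-cis C4=C5 geometry of the target.

Step 4
Reactants: 8 E-enoate
Product: 9 (E)-2-[2-(1,3-dioxolan-2-yl)ethyl]-4-(4-methoxybenzyloxy)but-2-en-1-ol
Conditions: DIBAL-H (2.5 equiv), CH2Cl2, −78 °C; Rochelle salt
Reagents that add atoms: none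
Why: DIBAL-H 1,2-reduction of an enoate gives the allylic C15 alcohol without touching the dioxolane, the PMB ether or the olefin geometry.

Step 5
Reactants: 9 C15 allylic alcohol
Product: 10 4-methoxyphenyl (PMP) ether of 9
Conditions: 4-MeOC6H4OH, PPh3, DIAD, THF, 0 °C → rt
Reagents that add atoms: 4-methoxyphenol COc1ccc(O)cc1
Why: Mitsunobu etherification of a primary allylic alcohol with an acidic phenol proceeds by direct SN2 and installs a C15 protecting group that is orthogonal to PMB (stable to DDQ, cleaved by Ce(IV)).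

Step 6
Reactants: 10 dioxolane PMP ether
Product: 11 (E)-6-(4-methoxybenzyloxy)-4-[(4-methoxyphenoxy)methyl]hex-4-enal (C1–C6 aldehyde, C3 cis to C6)
Conditions: 1 M HCl, THF, 40 °C
Reagents that add atoms: water O
Why: Acid-catalysed acetal hydrolysis frees the C1 aldehyde under conditions that benzyl-type and aryl ethers tolerate.

Step 7
Reactants: 4 α-phosphono lactone; 11 C1–C6 aldehyde
Product: 12 (3E,5S)-alkylidene lactone (C14 carbonyl tied to O8, C9 cis to C2)
Conditions: LiCl, DBU, MeCN, 0 °C → rt
Reagents that add atoms: none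
Why: Horner–Wadsworth–Emmons olefination under Masamune–Roush conditions is mild enough for the enolisable aldehyde and should favour the E-alkylidene lactone, which places C9 cis to C2 (ring-cis C10=C1) and erases the C10 epimer mixture.

Step 8
Reactants: 12 alkylidene lactone
Product: 13 (8S)-C8,C14-diol
Conditions: DIBAL-H (4 equiv), CH2Cl2, −78 → 0 °C; Rochelle salt
Reagents that add atoms: none
Why: Exhaustive DIBAL-H 1,2-reduction takes the conjugated lactone through the lactol to the secondary C8 and primary allylic C14 alcohols without conjugate reduction, C8 not being involved.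

Step 9
Reactants: 13 diol
Product: 14 O8,O14-bis(triisopropylsilyl) ether
Conditions: TIPSOTf (2.5 equiv), 2,6-lutidine, CH2Cl2, 0 °C → rt
Reagents that add atoms: triisopropylsilyl trifluoromethanesulfonate CC(C)[Si](OS(=O)(=O)C(F)(F)F)(C(C)C)C(C)C
Why: Silyl triflate silylation covers both hydroxyls and puts on O8 the bulky group that will later shield one face of C7.

Step 10
Reactants: 14 bis-TIPS bis-PMB ether
Product: 15 C6,C7-diol (PMP and TIPS ethers kept)
Conditions: DDQ (2.5 equiv), CH2Cl2/pH 7 buffer, 0 °C
Reagents that add atoms: none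
Why: Oxidative PMB cleavage works by benzylic hydride abstraction and hydrolysis, a path closed to the PMP ether because it has no benzylic C–H.

Step 11
Reactants: 15 C6,C7-diol
Product: 16 (8S)-C6,C7-dialdehyde (C6 enal, C7 α-silyloxy aldehyde)
Conditions: Dess–Martin periodinane (3 equiv), NaHCO3, CH2Cl2, 0 °C → rt
Reagents that add atoms: none
Why: Buffered Dess–Martin oxidation converts both primary alcohols into aldehydes under neutral conditions that should neither epimerise C8 nor isomerise the enal.

Step 12
Reactants: 16 dialdehyde; 17 methyl acrylate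
Product: 18 Morita–Baylis–Hillman adduct at C7 (both carbinol epimers)
Conditions: DABCO (1 equiv), methyl acrylate (excess), a little MeOH, rt
Reagents that add atoms: none
Why: In the Morita–Baylis–Hillman reaction the DABCO–acrylate zwitterion attacks the non-conjugated, inductively activated C7 aldehyde, whereas the β,β-disubstituted C6 enal is a poor electrophile and no Michael partner; the new carbinol centre disappears in step 13 and the weak base should leave C8 intact.

Step 13
Reactants: 18 Morita–Baylis–Hillman adduct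
Product: 20 methyl (Z)-2-(bromomethyl)enoate (CH2Br cis to C8 and ester trans to C8), via secondary mesylate 19 (not isolated)
Conditions: MsCl, Et3N, CH2Cl2, −30 → 0 °C; then LiBr, THF, 0 °C → rt
Reagents that add atoms: lithium bromide [Li+].[Br-]; methanesulfonyl chloride CS(=O)(=O)Cl (its atoms stay only in 19)
Why: Bromide attacks the acrylate CH2 terminus with loss of mesylate (SN2'), and allylic strain in the developing trisubstituted enoate places C8 trans to the ester, the usual Z outcome for such adducts.

Step 14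
Reactants: 20 Z-bromide
Product: 21 methyl (E)-2-[(4-methoxyphenoxy)methyl]enoate (C12-OPMP cis to C8, C6 enal kept)
Conditions: 4-MeOC6H4OH, K2CO3, MeCN, rt
Reagents that add atoms: 4-methoxyphenol COc1ccc(O)cc1
Why: Williamson aryl ether formation by direct SN2 at the primary allylic bromide keeps the olefin geometry and gives C12 the same protecting group as C15, so that both can fall in one later operation.

Step 15
Reactants: 21 enoate enal
Product: 22 C6 allylic alcohol (methyl ester kept)
Conditions: NaBH4, CeCl3·7H2O, MeOH/THF, −40 °C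
Reagents that add atoms: none
Why: Luche reduction attacks only the aldehyde in 1,2-fashion and leaves the enoate alone, which differentiates the two future ether termini C6 and C13.

Step 16
Reactants: 22 C6 allylic alcohol
Product: 24 C6 allylic chloride (methyl ester kept), via primary allylic mesylate 23 (not isolated)
Conditions: MsCl, 2,4,6-collidine, LiCl, DMF, 0 °C
Reagents that add atoms: lithium chloride [Li+].[Cl-]; methanesulfonyl chloride CS(=O)(=O)Cl (its atoms stay only in 23)
Why: Mesylation with in situ chloride displacement (Collington–Meyers conditions) turns primary allylic alcohols into the chlorides by SN2 without allylic transposition or loss of geometry.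

Step 17
Reactants: 24 chloro ester
Product: 25 C13 alcohol C6 chloride
Conditions: DIBAL-H (2.5 equiv), CH2Cl2, −78 °C; Rochelle salt
Reagents that add atoms: none
Why: DIBAL-H 1,2-reduction of the enoate at −78 °C leaves a primary allylic chloride untouched, so the chain now ends in one nucleophile (O13) and one electrophile (C6).

Step 18
Reactants: 25 hydroxy chloride
Product: 26 13-membered bis-allylic ether (ring O, C6, C5=C4, C3, C2, C1=C10, C9, C8, C7=C11, C13; C13 trans to C8; C12 and C15 as PMP ethers)
Conditions: NaH, cat. Bu4NI, THF, 45 °C, slow addition of 25 (final ca. 1 mM)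
Reagents that add atoms: none
Why: Intramolecular Williamson etherification (13-exo-tet) at high dilution joins O13 to the primary carbon C6, the fully substituted C4 blocks SN2', and no stereocentre or olefin takes part.

Step 19
Reactants: 26 macrocyclic bis-PMP ether
Product: 27 13-membered ether with free C12-OH and C15-OH
Conditions: (NH4)2Ce(NO3)6 (5 equiv), pyridine, MeCN/H2O 4:1, 0 °C
Reagents that add atoms: none
Why: Oxidative dearylation by Ce(IV) converts each 4-alkoxyanisole ring into benzoquinone and releases the alcohol, and the buffer protects the TIPS ethers and the bis-allylic ether.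

Step 20
Reactants: 27 macrocyclic ether diol
Product: 29 (6R,7S,8S)-cyclodeca-1(10),4-diene triol (C6-OH; C7 bearing C11(=C13H2)C12H2OH; C15-OH; O8 and O14 as TIPS ethers), via C6-lithiated dilithium dialkoxide 28 (not isolated)
Conditions: n-BuLi (3.5 equiv), THF, −78 → −20 °C; aq NH4Cl
Reagents that add atoms: n-butyllithium [Li]CCCC (lithium stays only in 28)
Why: The first two equivalents of base turn the C12 and C15 hydroxyls into lithium alkoxides, which shuts off metalation of those CH2 groups and any 1,4-loss of the C15 oxygen, and the third takes a proton from C6 to give the α-oxyallyl anion 28, which rearranges by a concerted suprafacial [2,3]-Wittig shift through the five-centre envelope C6–O–C13–C11–C7. The closest known reaction is the [2,3]-Wittig ring contraction of 13-membered bis-allylic ethers to germacradienols, applied here to a ring with two ring-cis olefins and two alkoxide arms. The ten-membered carbocycle is closed transannularly, by contraction and not by end-to-end cyclisation: C6–C7 forms while C13–O breaks and C11=C13 appears. C7 is controlled by C8, because A1,3 strain with the cis C12 arm keeps H8 in the olefin plane, so the OTIPS group covers one face of C7 and C6 arrives on the other, the face on which the C9 tether lies. C6 is controlled relative to C7 by the C7=C11 geometry (C13 trans to C8) with C5 exo on the envelope, which leads to the 6,7-anti array needed for the trans-lactone. The selectivity needed is C6 over C13 metalation and [2,3] over [1,2] shift: C6-H2 is flanked only by the ring oxygen and a vinylic CH and its anion bonds to the CH terminus C7, whereas a C13 anion would have to build a quaternary C4, and the low temperature disfavours the radical [1,2] pathway.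

Step 21
Reactants: 29 triol
Product: 31 (6R,7S,8S)-6,12-olide with α-methylene group and C15 enal (O8 and O14 as TIPS ethers), via C12 lactol 30 (not isolated)
Conditions: TEMPO (0.2 equiv), PhI(OAc)2 (3.5 equiv), CH2Cl2, rt
Reagents that add atoms: none
Why: Oxoammonium (TEMPO/PhI(OAc)2) oxidation prefers primary alcohols, so C15-OH gives the enal and C12-OH gives an aldehyde that is trapped by C6-OH as lactol 30 and oxidised on to the γ-lactone (oxidative lactonisation of a 1,4-diol), C15 being trans to C6 and so unable to form a competing lactol.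

Step 22
Reactants: 31 bis-TIPS lactone
Product: 32 (6R,7R,8S)-8,14-diol lactone enal
Conditions: HF·pyridine, THF, 0 °C → rt
Reagents that add atoms: none
Why: Fluoride-mediated desilylation in an acidic medium removes both TIPS groups without the base-induced translactonisation to O8 or conjugate additions that a basic fluoride source could cause.

Step 23
Reactants: 32 diol
Product: 33 C14 monoacetate (C8-OH free)
Conditions: AcCl (1.1 equiv), 2,4,6-collidine, CH2Cl2, −78 °C
Reagents that add atoms: acetyl chloride CC(=O)Cl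
Why: Acetylation with acetyl chloride and a hindered pyridine at low temperature discriminates sharply between a primary and a hindered secondary alcohol.

Step 24
Reactants: 34 ethyl 2-(hydroxymethyl)acrylate
Product: 35 ethyl 2-[(tert-butyldimethylsilyloxy)methyl]acrylate
Conditions: TBSCl, imidazole, CH2Cl2, 0 °C → rt
Reagents that add atoms: tert-butyldimethylsilyl chloride CC(C)(C)[Si](C)(C)Cl
Why: Standard silylation of a primary alcohol masks the side-chain hydroxyl so that it cannot compete in the later esterification.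

Step 25
Reactants: 35 silylated ester
Product: 36 2-[(tert-butyldimethylsilyloxy)methyl]acrylic acid
Conditions: LiOH, THF/H2O, 0 °C → rt; cold dilute HCl to pH 4
Reagents that add atoms: lithium hydroxide [Li+].[OH-]
Why: Saponification of the unhindered ethyl ester is faster than conjugate addition of hydroxide to the α-substituted acrylate, and the TBS ether survives the brief mild acidification.

Step 26
Reactants: 33 C8 alcohol; 36 side-chain acid
Product: 37 C8 ester with TBS-protected side chain
Conditions: DCC, cat. DMAP, CH2Cl2, 0 °C → rt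
Reagents that add atoms: none
Why: Steglich esterification acylates the only free hydroxyl with retention at C8, since the C8–O bond is not broken.

Step 27
Reactants: 37 TBS-protected ester
Product: 38 target CNP0198933.2 (6R,7R,8S)
Conditions: HF·pyridine, THF, 0 °C
Reagents that add atoms: none
Why: Mild acidic fluoride desilylation frees the primary side-chain alcohol and leaves the acetate, both acrylate-type esters, the enal and the lactone untouched.

**Compound list**
1 | (S)-4-methoxybenzyl glycidyl ether | O1[C@H](COCc2ccc(OC)cc2)C1 | starting material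
2 | triethyl phosphonoacetate | CCOC(=O)CP(=O)(OCC)OCC | starting material
3 | ethyl (4S)-2-(diethoxyphosphoryl)-4-hydroxy-5-(4-methoxybenzyloxy)pentanoate (present as its alkoxide) | CCOC(=O)C(C[C@H](O)COCc1ccc(OC)cc1)P(=O)(OCC)OCC | intermediate
4 | (5S)-3-(diethoxyphosphoryl)-5-[(4-methoxybenzyloxy)methyl]oxolan-2-one | O=C1O[C@H](COCc2ccc(OC)cc2)CC1P(=O)(OCC)OCC | intermediate
5 | 2-(2-bromoethyl)-1,3-dioxolane | BrCCC1OCCO1 | starting material
6 | ethyl 2-(diethoxyphosphoryl)-4-(1,3-dioxolan-2-yl)butanoate | CCOC(=O)C(CCC1OCCO1)P(=O)(OCC)OCC | intermediate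
7 | (4-methoxybenzyloxy)acetaldehyde | O=CCOCc1ccc(OC)cc1 | starting material
8 | ethyl (E)-2-[2-(1,3-dioxolan-2-yl)ethyl]-4-(4-methoxybenzyloxy)but-2-enoate | CCOC(=O)/C(CCC1OCCO1)=C/COCc1ccc(OC)cc1 | intermediate
9 | (E)-2-[2-(1,3-dioxolan-2-yl)ethyl]-4-(4-methoxybenzyloxy)but-2-en-1-ol | OC/C(CCC1OCCO1)=C/COCc1ccc(OC)cc1 | intermediate
10 | PMP ether of 9 | COc1ccc(OC/C(CCC2OCCO2)=C/COCc2ccc(OC)cc2)cc1 | intermediate
11 | (E)-6-(4-methoxybenzyloxy)-4-[(4-methoxyphenoxy)methyl]hex-4-enal | O=CCC/C(COc1ccc(OC)cc1)=C\COCc1ccc(OC)cc1 | intermediate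
12 | (3E,5S)-alkylidene lactone, C1–C10 chain complete | O1[C@H](COCc2ccc(OC)cc2)C/C(C1=O)=C\CC/C(COc1ccc(OC)cc1)=C\COCc1ccc(OC)cc1 | intermediate
13 | (8S)-C8,C14-diol | O[C@H](COCc1ccc(OC)cc1)C/C(CO)=C\CC/C(COc1ccc(OC)cc1)=C\COCc1ccc(OC)cc1 | intermediate
14 | O8,O14-bis-TIPS ether | CC(C)[Si](C(C)C)(C(C)C)O[C@H](COCc1ccc(OC)cc1)C/C(CO[Si](C(C)C)(C(C)C)C(C)C)=C\CC/C(COc1ccc(OC)cc1)=C\COCc1ccc(OC)cc1 | intermediate
15 | C6,C7-diol | CC(C)[Si](C(C)C)(C(C)C)O[C@H](CO)C/C(CO[Si](C(C)C)(C(C)C)C(C)C)=C\CC/C(COc1ccc(OC)cc1)=C\CO | intermediate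
16 | (8S)-C6,C7-dialdehyde | CC(C)[Si](C(C)C)(C(C)C)O[C@H](C=O)C/C(CO[Si](C(C)C)(C(C)C)C(C)C)=C\CC/C(COc1ccc(OC)cc1)=C\C=O | intermediate
17 | methyl acrylate | C=CC(=O)OC | starting material
18 | Morita–Baylis–Hillman adduct at C7 | CC(C)[Si](C(C)C)(C(C)C)O[C@H](C(O)C(=C)C(=O)OC)C/C(CO[Si](C(C)C)(C(C)C)C(C)C)=C\CC/C(COc1ccc(OC)cc1)=C\C=O | intermediate
19 | C7 mesylate of 18 | CC(C)[Si](C(C)C)(C(C)C)O[C@H](C(OS(C)(=O)=O)C(=C)C(=O)OC)C/C(CO[Si](C(C)C)(C(C)C)C(C)C)=C\CC/C(COc1ccc(OC)cc1)=C\C=O | intermediate
20 | methyl (Z)-2-(bromomethyl)enoate, C6 enal | CC(C)[Si](C(C)C)(C(C)C)O[C@H](/C=C(\CBr)C(=O)OC)C/C(CO[Si](C(C)C)(C(C)C)C(C)C)=C\CC/C(COc1ccc(OC)cc1)=C\C=O | intermediate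
21 | methyl (E)-2-[(4-methoxyphenoxy)methyl]enoate, C6 enal | CC(C)[Si](C(C)C)(C(C)C)O[C@H](/C=C(\COc1ccc(OC)cc1)C(=O)OC)C/C(CO[Si](C(C)C)(C(C)C)C(C)C)=C\CC/C(COc1ccc(OC)cc1)=C\C=O | intermediate
22 | C6 allylic alcohol, methyl ester | CC(C)[Si](C(C)C)(C(C)C)O[C@H](/C=C(\COc1ccc(OC)cc1)C(=O)OC)C/C(CO[Si](C(C)C)(C(C)C)C(C)C)=C\CC/C(COc1ccc(OC)cc1)=C\CO | intermediate
23 | C6 allylic mesylate, methyl ester | CC(C)[Si](C(C)C)(C(C)C)O[C@H](/C=C(\COc1ccc(OC)cc1)C(=O)OC)C/C(CO[Si](C(C)C)(C(C)C)C(C)C)=C\CC/C(COc1ccc(OC)cc1)=C\COS(C)(=O)=O | intermediate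
24 | C6 allylic chloride, methyl ester | CC(C)[Si](C(C)C)(C(C)C)O[C@H](/C=C(\COc1ccc(OC)cc1)C(=O)OC)C/C(CO[Si](C(C)C)(C(C)C)C(C)C)=C\CC/C(COc1ccc(OC)cc1)=C\CCl | intermediate
25 | C13 alcohol, C6 chloride | CC(C)[Si](C(C)C)(C(C)C)O[C@H](/C=C(\COc1ccc(OC)cc1)CO)C/C(CO[Si](C(C)C)(C(C)C)C(C)C)=C\CC/C(COc1ccc(OC)cc1)=C\CCl | intermediate
26 | 13-membered bis-allylic ether, C12 and C15 as PMP ethers | CC(C)[Si](C(C)C)(C(C)C)O[C@H]1C/C(CO[Si](C(C)C)(C(C)C)C(C)C)=C\CC/C(COc2ccc(OC)cc2)=C\COC/C(COc2ccc(OC)cc2)=C/1 | intermediate
27 | 13-membered ether, C12-OH and C15-OH free | CC(C)[Si](C(C)C)(C(C)C)O[C@H]1C/C(CO[Si](C(C)C)(C(C)C)C(C)C)=C\CC/C(CO)=C\COC/C(CO)=C/1 | intermediate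
28 | C6-lithiated dilithium dialkoxide of 27 | CC(C)[Si](C(C)C)(C(C)C)O[C@H]1C/C(CO[Si](C(C)C)(C(C)C)C(C)C)=C\CC/C(CO[Li])=C\C([Li])OC/C(CO[Li])=C/1 | intermediate
29 | (6R,7S,8S)-cyclodeca-1(10),4-diene triol | CC(C)[Si](C(C)C)(C(C)C)O[C@H]1C/C(CO[Si](C(C)C)(C(C)C)C(C)C)=C\CC/C(CO)=C\[C@@H](O)[C@@H]1C(=C)CO | intermediate
30 | C12 lactol, C15 enal | CC(C)[Si](C(C)C)(C(C)C)O[C@H]1C/C(CO[Si](C(C)C)(C(C)C)C(C)C)=C\CC/C(C=O)=C\[C@H]2OC(O)C(=C)[C@H]12 | intermediate
31 | (6R,7S,8S)-6,12-olide, C15 enal, O8 and O14 TIPS | CC(C)[Si](C(C)C)(C(C)C)O[C@H]1C/C(CO[Si](C(C)C)(C(C)C)C(C)C)=C\CC/C(C=O)=C\[C@H]2OC(=O)C(=C)[C@H]12 | intermediate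
32 | (6R,7R,8S)-8,14-diol lactone enal | O[C@H]1C/C(CO)=C\CC/C(C=O)=C\[C@H]2OC(=O)C(=C)[C@H]12 | intermediate
33 | C14 acetate, C8-OH free | O[C@H]1C/C(COC(C)=O)=C\CC/C(C=O)=C\[C@H]2OC(=O)C(=C)[C@H]12 | intermediate
34 | ethyl 2-(hydroxymethyl)acrylate | C=C(CO)C(=O)OCC | starting material
35 | ethyl 2-[(tert-butyldimethylsilyloxy)methyl]acrylate | C=C(CO[Si](C)(C)C(C)(C)C)C(=O)OCC | intermediate
36 | 2-[(tert-butyldimethylsilyloxy)methyl]acrylic acid | C=C(CO[Si](C)(C)C(C)(C)C)C(=O)O | intermediate
37 | C8 ester with TBS-protected side chain | C=C(CO[Si](C)(C)C(C)(C)C)C(=O)O[C@H]1C/C(COC(C)=O)=C\CC/C(C=O)=C\[C@H]2OC(=O)C(=C)[C@H]12 | intermediate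
38 | CNP0198933.2 | C=C(CO)C(=O)O[C@H]1C/C(COC(C)=O)=C\CC/C(C=O)=C\[C@H]2OC(=O)C(=C)[C@H]12 | target

Total step count: 27.
Longest linear sequence: 24 steps (steps 2–23, then 26 and 27).

**Steps most likely to fail**

**Risk 1, step 20.**
- What may go wrong: the base may metalate C13, possibly helped by the neighbouring C12 alkoxide. This could be followed by loss of the C8 silyloxy group in a 1,4-elimination or by a shift onto C4. A [1,2]-shift, drift of the C4=C5 geometry in the delocalised anion, or poor facial selectivity at C7 are also possible.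
- Fallback: it sets out from bromide 20, which already holds the C6 enal and a 2-(bromomethyl)enoate.
- A macrocyclic Barbier closure of Nozaki–Hiyama type (CrCl2, THF/DMF, high dilution) forms the same C6–C7 bond by SE2' attack of the allylchromium on the enal. The CH2Br carbon becomes the exocyclic methylene and the C6 alkoxide closes onto the methyl ester, giving the C15-O-PMP 6,12-olide F1. The 6,7-relationship would have to be checked at this point.
- Ceric ammonium nitrate then frees the C15 allylic alcohol lactone F2, and MnO2 oxidises it to the enal. The route is rejoined at 31.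

**Risk 2, step 18.**
- What may go wrong: intermolecular etherification (oligomerisation) may outrun ring closure, or the allylic chloride may be lost by elimination.
- Fallback: it sets out from hydroxy ester 22 and closes the ring by acylation instead of alkylation.
- LiOH saponification gives the seco acid F3, and Yamaguchi macrolactonisation gives the 13-membered enoate lactone F4, with C13 as the carbonyl carbon.
- Reductive acetylation (DIBAL-H at −78 °C, then Ac2O, pyridine, DMAP) gives the α-acetoxy ether F5. Ionic reduction (Et3SiH, BF3·OEt2, −78 °C) removes the acetoxy group. The route is rejoined at 26.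

**Risk 3, step 12.**
- What may go wrong: addition to the hindered α-silyloxy aldehyde may be slow, so that long contact with the amine allows epimerisation at C8 or geometrical drift of the enal.

**Further compounds**
F1 | step 20 | 6,12-olide with C15-O-PMP, O8 and O14 TIPS | CC(C)[Si](C(C)C)(C(C)C)O[C@H]1C/C(CO[Si](C(C)C)(C(C)C)C(C)C)=C\CC/C(COc3ccc(OC)cc3)=C\[C@H]2OC(=O)C(=C)[C@H]12
F2 | step 20 | 6,12-olide with C15-OH, O8 and O14 TIPS | CC(C)[Si](C(C)C)(C(C)C)O[C@H]1C/C(CO[Si](C(C)C)(C(C)C)C(C)C)=C\CC/C(CO)=C\[C@H]2OC(=O)C(=C)[C@H]12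
F3 | step 18 | seco acid (C13 carboxylic acid, C6-OH) | CC(C)[Si](C(C)C)(C(C)C)O[C@H](/C=C(\COc1ccc(OC)cc1)C(=O)O)C/C(CO[Si](C(C)C)(C(C)C)C(C)C)=C\CC/C(COc1ccc(OC)cc1)=C\CO
F4 | step 18 | 13-membered enoate lactone (C13 carbonyl) | CC(C)[Si](C(C)C)(C(C)C)O[C@H]1C/C(CO[Si](C(C)C)(C(C)C)C(C)C)=C\CC/C(COc2ccc(OC)cc2)=C\COC(=O)/C(COc2ccc(OC)cc2)=C/1
F5 | step 18 | 13-membered α-acetoxy ether (acetoxy on C13) | CC(C)[Si](C(C)C)(C(C)C)O[C@H]1C/C(CO[Si](C(C)C)(C(C)C)C(C)C)=C\CC/C(COc2ccc(OC)cc2)=C\COC(OC(C)=O)/C(COc2ccc(OC)cc2)=C/1
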